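## Structural features

The target is a 2,3-dihydro-1-benzofuran: a benzene ring fused to a five-membered ring made of O1, C2 and C3. C5, para to O1, carries an (E)-propenoic acid, and C2 carries a propan-2-yl chain whose terminal CH2O is esterified by (E)-4-hydroxycinnamic acid. The only stereocentres are C2 (S) and the adjacent exocyclic methine C1' (S). Along the chain C3–C2–C1'–CH2O the ring oxygen and the methyl group are syn, the opposite of the anti preference usually associated with uncatalysed dialkylborane addition to 1,1-disubstituted allylic ethers. Fragile points are the free acid, the free phenol, two cinnamoyl Michael acceptors and the ester linking the two halves, which rule out hydrolytic, strongly nucleophilic or reducing conditions late on; C2 also becomes epimerisable whenever a carbonyl group is attached to it. The real difficulty is stereochemical: two contiguous centres joined by a freely rotating bond, one inside the ring and one outside. The key step exploits the fact that C2 is a single carbon bonded to both C3 and O1, the two termini of an ortho-quinone methide, so one ylide carbon carrying a carbonyl handle can be inserted between them. For the halogen to end at C5 the methide must derive from a 5-bromo-2-hydroxybenzyl unit (bromine para to the phenol oxygen); a 4-bromo-2-hydroxybenzyl unit would place it at C6.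

## Logic of the disconnections

**17 ⇒ 16.** The O–C(CH3)3 bond of a tert-butyl ester on the propenoic acid is cut. The acid is thereby masked through the esterification, where a free acid would compete. The forward step must remove the group by acid without touching the cinnamate ester or alkylating the phenol.

**16 ⇒ 14 + 15.** The CH2–O bond of the linking ester is cut, with the side-chain carbon as the electrophile. This removes the whole phenolic acid as one commercial piece and needs no phenol protection. The forward step must make the carboxylate, not the phenol, the nucleophile.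

**14 ⇒ 12 + 13.** The C5–vinyl bond is cut. The arm becomes an aryl bromide that is inert in every earlier step, plus a commercial acrylate. The forward arylation must be E-selective in the presence of a free primary alcohol. It has to follow the hydride step, because an acrylate would not survive a copper hydride.

**12 ⇒ 10 (through 11).** The CH2–O bond and the C1'–H bond are cut, tracing the alcohol to a 1,1-disubstituted alkene. This erases the second stereocentre. The forward step must add H and boron with anti-Markovnikov regiochemistry and choose the alkene face by catalyst control, since the syn relationship is needed.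

**10 ⇒ 9.** The C1'=CH2 bond is cut to a methyl ketone. The forward methylenation must be non-basic because C2 in 9 is enolisable.

**9 ⇒ 8.** The C1'–CH3 bond is cut, leaving an N-methoxy-N-methylamide. The forward step must deliver exactly one methyl group and must not exchange the aryl bromide.

**8 ⇒ 3 + 4 (carrier 5; through 6 and 7).** The bonds C3–C2 and O1–C2 are cut. The ring falls apart into the four-atom unit 7, released from 3, and the one-carbon ylide derived from 6, which is made from 4 and 5. Ring and C2 stereocentre arise together from achiral, commercial-type pieces. The forward step demands that 4 be fully converted into 6 before base and phenol are present, that 7 be released slowly, and that the chiral ammonium group control the face of the ylide.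

**3 ⇒ 1 + 2.** The benzylic C–S bond is cut. The sulfone is a bench-stable store for 7. The forward step needs only acid-promoted ionisation of the benzylic alcohol and S-alkylation of the sulfinate.

## Other disconnections considered

**Alternative 1:** The cut is C3a–C3 and O1–C2, giving 4-bromo-2-iodophenol A1 and the diene tert-butyl(dimethyl)[(2-methylidenebut-3-en-1-yl)oxy]silane A2. In the forward step Pd2(dba)3 (zerovalent palladium) with a chiral sulfinamide phosphine would add into the C–I bond and carbopalladate the unsubstituted vinyl terminus of A2. The phenoxide would then attack the internal carbon of the resulting π-allyl complex, closing the ring to tert-butyl({2-[(2S)-5-bromo-2,3-dihydro-1-benzofuran-2-yl]prop-2-en-1-yl}oxy)dimethylsilane A3.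
- In favour: the chiral element is catalytic, and A3 already holds all three side-chain carbons and the oxygen. Desilylation and a face-selective hydrogenation of the 1,1-disubstituted allylic alcohol would lead to 12 in about three steps from A1.
- Against: C–I must be discriminated from C–Br at every turnover. A2 is not an article of commerce and is prone to dimerise. The diene has two different termini and the allyl unit two different ends, so regiochemistry must be won twice. The hydrogenation has to spare the aryl bromide.
- Comparison: on structure both plans use the same C5 bromide and both leave C1' to a second, independent asymmetric reduction, so they are equal there. On mechanism the alternative is catalytic in chirality and the chosen plan spends a stoichiometric (recoverable) alkaloid, so the alternative is better on that point, while the chosen plan has no halogen-selectivity or regiochemical question. On step economy from ring formation to 12 the alternative is the shorter if the preparation of A2 is not counted, and about equal if it is.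

**Alternative 2:** The cut is C2–C3. The precursor would be N'-[(E)-{5-bromo-2-[(2R)-3-{[tert-butyl(dimethyl)silyl]oxy}-2-methylpropoxy]phenyl}methylidene]-4-methylbenzenesulfonohydrazide A5, assembled from the chiral-pool ester methyl (2S)-3-hydroxy-2-methylpropanoate A4 by silylation, reduction, aryl ether formation and hydrazone condensation. In the forward step base would liberate the aryldiazomethane. A chiral Co(por*) complex (divalent cobalt) would then abstract one O–CH2 hydrogen through a cobalt carbene radical and close the ring by radical substitution, or Rh2(PTAD)4 would insert in concert, giving tert-butyl({(2S)-2-[(2S)-5-bromo-2,3-dihydro-1-benzofuran-2-yl]propyl}oxy)dimethylsilane A6.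
- In favour: C1' is bought rather than made, so its configuration is beyond doubt and it is never epimerisable. A6 holds both stereocentres and is one desilylation away from 12.
- Against: the catalyst must choose between two diastereotopic hydrogens next to an existing stereocentre, so a mismatched pairing is possible. Insertion into the tertiary C1'–H (six-membered ring) and azine formation would compete. The porphyrin catalyst is not a catalogue item. A5 takes about four steps.
- Comparison: on structure the alternative is better, because only one new stereocentre has to be created and the other is secure. On mechanism it needs one asymmetric event where the chosen plan needs two, which is also in its favour, but that event is a C–H selection with several competing sites, whereas the chosen annulation has a single electrophilic carbon. On step economy it would need about six steps to 12 against five, so the chosen plan is slightly better.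

**Alternative 3:** The cut is O1–C2 and C1'–C2' (the carboxyl carbon), giving 4-bromo-2-[(2E)-but-2-en-1-yl]phenol A7, carbon monoxide and methanol. In the forward step PdCl2(MeCN)2 (divalent palladium) with a chiral bis(oxazoline) and CuCl2 as reoxidant would effect anti attack of the phenol on the coordinated alkene and CO insertion into the C1'–Pd bond with retention. Methanolysis would then give methyl (2R)-2-[(2S)-5-bromo-2,3-dihydro-1-benzofuran-2-yl]propanoate A8.
- In favour: both stereocentres are set in one step, and their relative configuration follows stereospecifically from the E geometry. A7 is about two conventional steps from commerce (O-alkylation with a branched butenyl unit, then aromatic Claisen rearrangement), and one ester reduction of A8 gives 12.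
- Against: oxypalladation of phenols can run syn or anti depending on chloride concentration and ligand, and a switch would invert the relative configuration. β-Hydride elimination from the secondary alkylpalladium competes with CO insertion. High enantioselectivity with simple E-disubstituted alkenes is the weak point of this reaction class. A8 has an epimerisable α-centre. CuCl2 can chlorinate, and CO must be handled.
- Comparison: on structure and step economy the alternative is better, with about four steps to 12 against five and both centres from one event. On mechanism the chosen plan is the more predictable, since its C2-forming step has one electrophilic site and a defined inversion in the closure, while the alternative rests on a stereochemical course that is known to be condition-dependent.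

Key step: step 2

Assumptions:
- The ammonium ylide is derived from whichever pseudo-enantiomer, quinidine or quinine, delivers the (S)-amide; the procedure is the same with either.
- DTBM-SEGPHOS is taken as whichever ligand antipode gives (S) at C1'.

## Route

Step 1
Reactants: 1 4-bromo-2-(hydroxymethyl)phenol (5-bromo-2-hydroxybenzyl alcohol); 2 sodium 4-methylbenzenesulfinate
Product: 3 4-bromo-2-[(4-methylphenyl)sulfonylmethyl]phenol
Conditions: 2 (1.5 equiv), HCO2H/H2O (1:1), rt → 50 °C
Reagents that add atoms: none
Why: Acid-promoted ionisation of the ortho-hydroxybenzylic alcohol (assisted by the phenol oxygen) followed by S-alkylation of the sulfinate, a known way to 2-(sulfonylmethyl)phenols; any O-sulfinate ester reverts under the acid and funnels to the sulfone.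

Step 2
Reactants: 3 4-bromo-2-[(4-methylphenyl)sulfonylmethyl]phenol; 4 2-bromo-N-methoxy-N-methylacetamide; 5 quinidine or quinine (whichever gives the (S)-amide; stoichiometric chiral amine, recovered)
Product: 8 (2S)-5-bromo-N-methoxy-N-methyl-2,3-dihydro-1-benzofuran-2-carboxamide, via quinidinium or quininium bromide 6 (not isolated), via ortho-quinone methide 7 (not isolated)
Conditions: 4 (1.3 equiv), 5 (1.35 equiv), THF, rt, 16 h, evaporate; then 3 (1.0 equiv), Cs2CO3 (2.5 equiv), CH2Cl2, 0 °C → rt, 24 h
Reagents that add atoms: none
Why: The alkaloid first displaces bromide from 4 at its quinuclidine nitrogen to give 6, so that no free alkyl bromide remains to O-alkylate the phenoxide; Cs2CO3 then removes the phenolic proton of 3, which expels 4-methylbenzenesulfinate to give 7, and deprotonates 6 between N+ and C=O to give the amide-stabilised ammonium ylide. The ylide carbon adds to the exocyclic CH2 of 7 (bond C3–C2), the ring regaining aromaticity as a phenoxide, and the phenoxide then displaces the alkaloid from C2 in an intramolecular SN2 reaction with inversion (bond O1–C2), a 5-exo-tet closure. The closest known reaction type is the formal [4+1] annulation of sulfone-derived ortho-quinone methides with cinchona-derived ammonium ylides of α-bromo amides, and with sulfonium ylides. The single new stereocentre, C2, is controlled by the chiral quinuclidinium group, which screens one face of the ylide in the C–C bond-forming step; because the two betaine diastereomers can interconvert through the ylide, the ring closure can add a second selection for the faster-cyclising one. Regioselectivity is not in question, since the methide CH2 is the only soft electrophilic site of 7 and attack there restores the aromatic ring. The selectivity that matters is capture by the ylide versus oligomerisation of the unsubstituted methide, and it is secured by the slow, heterogeneous release of 7 in the presence of an excess of ylide. The C2–H of the tertiary amide product is not removed by carbonate, so the configuration should hold.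

Step 3
Reactants: 8 (2S)-5-bromo-N-methoxy-N-methyl-2,3-dihydro-1-benzofuran-2-carboxamide
Product: 9 1-[(2S)-5-bromo-2,3-dihydro-1-benzofuran-2-yl]ethan-1-one
Conditions: MeMgBr (1.5 equiv), THF, −20 → 0 °C; cold sat. aq. NH4Cl
Reagents that add atoms: methylmagnesium bromide, C[Mg]Br
Why: Weinreb ketone synthesis: the magnesium chelate holds the tetrahedral adduct until the quench, so only one methyl group is delivered, and MeMgBr does not exchange with the aryl bromide at this temperature. A cold, buffered quench keeps the enolisable α-aryloxy ketone from epimerising at C2.

Step 4
Reactants: 9 1-[(2S)-5-bromo-2,3-dihydro-1-benzofuran-2-yl]ethan-1-one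
Product: 10 (2S)-5-bromo-2-(prop-1-en-2-yl)-2,3-dihydro-1-benzofuran
Conditions: Cp2TiMe2 (2.5 equiv), toluene/THF, 65 °C, dark
Reagents that add atoms: dimethyltitanocene (Cp2TiMe2), C[Ti](C)(C1C=CC=C1)C1C=CC=C1
Why: Petasis methylenation: thermolysis of Cp2TiMe2 gives Cp2Ti=CH2, which turns C=O into C=CH2 through an oxatitanacyclobutane. The reagent is non-basic, which is why it is preferred to a phosphorus ylide for a ketone with an epimerisable α-centre.

Step 5
Reactants: 10 (2S)-5-bromo-2-(prop-1-en-2-yl)-2,3-dihydro-1-benzofuran
Product: 12 (2S)-2-[(2S)-5-bromo-2,3-dihydro-1-benzofuran-2-yl]propan-1-ol, via pinacol boronate 11 (not isolated)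
Conditions: CuCl (5 mol%), DTBM-SEGPHOS (5.5 mol%, the enantiomer that furnishes (S) at C1'), KOt-Bu (10 mol%), HBpin (1.5 equiv), THF, rt; then NaOH, H2O2, THF/H2O, 0 °C
Reagents that add atoms: pinacolborane (HBpin), [H]B1OC(C)(C)C(C)(C)O1 (boron of 11); hydrogen peroxide, OO (oxygen of 12)
Why: Catalytic enantioselective hydroboration of an unactivated 1,1-disubstituted alkene with ligated CuH (monovalent copper): hydrocupration places copper on the terminal CH2 and hydrogen on C1', the bulky bisphosphine choosing the alkene face so that C1' is set (S) by catalyst control, and σ-bond metathesis with HBpin gives 11; alkaline peroxide then replaces boron by oxygen at the CH2 without touching either stereocentre. Copper sits on the carbon remote from C2, so β-aryloxide elimination with ring opening cannot occur, and aryl bromides are tolerated by this catalyst.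

Step 6
Reactants: 12 (2S)-2-[(2S)-5-bromo-2,3-dihydro-1-benzofuran-2-yl]propan-1-ol; 13 tert-butyl prop-2-enoate (tert-butyl acrylate)
Product: 14 tert-butyl (2E)-3-[(2S)-2-[(2S)-1-hydroxypropan-2-yl]-2,3-dihydro-1-benzofuran-5-yl]prop-2-enoate
Conditions: 13 (2 equiv), Pd2(dba)3 (2 mol%), [HP(t-Bu)3]BF4 (8 mol%), Cy2NMe (1.5 equiv), 1,4-dioxane, 70 °C
Reagents that add atoms: none
Why: Mizoroki–Heck reaction: oxidative addition into the C5–Br bond, syn insertion of the acrylate and syn β-hydride elimination give the E-cinnamate. The electron-rich P(t-Bu)3 ligand is chosen because the bromide is para to an ether oxygen; the free primary alcohol and both stereocentres are spectators.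

Step 7
Reactants: 14 tert-butyl (2E)-3-[(2S)-2-[(2S)-1-hydroxypropan-2-yl]-2,3-dihydro-1-benzofuran-5-yl]prop-2-enoate; 15 (2E)-3-(4-hydroxyphenyl)prop-2-enoic acid (p-coumaric acid)
Product: 16 tert-butyl (2E)-3-[(2S)-2-[(2S)-1-{[(2E)-3-(4-hydroxyphenyl)prop-2-enoyl]oxy}propan-2-yl]-2,3-dihydro-1-benzofuran-5-yl]prop-2-enoate
Conditions: 15 (1.3 equiv), PPh3 (1.4 equiv), DIAD (1.4 equiv), THF, 0 °C → rt
Reagents that add atoms: none
Why: Mitsunobu esterification: the alcohol is activated as its alkoxyphosphonium ion and displaced by the carboxylate of 15, which is several pKa units more acidic than its phenol and therefore reacts chemoselectively without protection. Displacement takes place at the CH2, so neither stereocentre is touched.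

Step 8
Reactants: 16 tert-butyl (2E)-3-[(2S)-2-[(2S)-1-{[(2E)-3-(4-hydroxyphenyl)prop-2-enoyl]oxy}propan-2-yl]-2,3-dihydro-1-benzofuran-5-yl]prop-2-enoate
Product: 17 (2E)-3-[(2S)-2-[(2S)-1-{[(2E)-3-(4-hydroxyphenyl)prop-2-enoyl]oxy}propan-2-yl]-2,3-dihydro-1-benzofuran-5-yl]prop-2-enoic acid (target)
Conditions: CF3CO2H/CH2Cl2 (1:4), 0 °C → rt
Reagents that add atoms: none
Why: Acidolysis of the tert-butyl ester by alkyl–oxygen cleavage with loss of 2-methylpropene; the primary cinnamate ester, the aryl alkyl ether of the ring and the phenol are stable to dilute trifluoroacetic acid at or below room temperature.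

## Compound list

1 | 4-bromo-2-(hydroxymethyl)phenol (5-bromo-2-hydroxybenzyl alcohol) | OCc1cc(Br)ccc1O | starting material
2 | sodium 4-methylbenzenesulfinate | Cc1ccc(cc1)S(=O)[O-].[Na+] | starting material
3 | 4-bromo-2-[(4-methylphenyl)sulfonylmethyl]phenol | Cc1ccc(cc1)S(=O)(=O)Cc1cc(Br)ccc1O | intermediate
4 | 2-bromo-N-methoxy-N-methylacetamide | CON(C)C(=O)CBr | starting material
5 | quinidine or quinine, (5-ethenyl-1-azabicyclo[2.2.2]octan-2-yl)(6-methoxyquinolin-4-yl)methanol (a single alkaloid, drawn without stereodescriptors here and in 6) | COC1=CC2=C(C=CN=C2C=C1)C(C3CC4CCN3CC4C=C)O | starting material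
6 | N-[2-[methoxy(methyl)amino]-2-oxoethyl]quinidinium or quininium bromide (alkylated at the quinuclidine nitrogen) | COC1=CC2=C(C=CN=C2C=C1)C(C3CC4CC[N+]3(CC(=O)N(C)OC)CC4C=C)O.[Br-] | intermediate
7 | 4-bromo-6-methylidenecyclohexa-2,4-dien-1-one | C=C1C=C(Br)C=CC1=O | intermediate
8 | (2S)-5-bromo-N-methoxy-N-methyl-2,3-dihydro-1-benzofuran-2-carboxamide | CON(C)C(=O)[C@@H]1Cc2cc(Br)ccc2O1 | intermediate
9 | 1-[(2S)-5-bromo-2,3-dihydro-1-benzofuran-2-yl]ethan-1-one | CC(=O)[C@@H]1Cc2cc(Br)ccc2O1 | intermediate
10 | (2S)-5-bromo-2-(prop-1-en-2-yl)-2,3-dihydro-1-benzofuran | CC(=C)[C@@H]1Cc2cc(Br)ccc2O1 | intermediate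
11 | 2-{(2S)-2-[(2S)-5-bromo-2,3-dihydro-1-benzofuran-2-yl]propyl}-4,4,5,5-tetramethyl-1,3,2-dioxaborolane | C[C@@H](CB1OC(C)(C)C(C)(C)O1)[C@@H]1Cc2cc(Br)ccc2O1 | intermediate
12 | (2S)-2-[(2S)-5-bromo-2,3-dihydro-1-benzofuran-2-yl]propan-1-ol | C[C@@H](CO)[C@@H]1Cc2cc(Br)ccc2O1 | intermediate
13 | tert-butyl prop-2-enoate (tert-butyl acrylate) | C=CC(=O)OC(C)(C)C | starting material
14 | tert-butyl (2E)-3-[(2S)-2-[(2S)-1-hydroxypropan-2-yl]-2,3-dihydro-1-benzofuran-5-yl]prop-2-enoate | C[C@@H](CO)[C@@H]1Cc2cc(/C=C/C(=O)OC(C)(C)C)ccc2O1 | intermediate
15 | (2E)-3-(4-hydroxyphenyl)prop-2-enoic acid (p-coumaric acid) | OC(=O)/C=C/c1ccc(O)cc1 | starting material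
16 | tert-butyl (2E)-3-[(2S)-2-[(2S)-1-{[(2E)-3-(4-hydroxyphenyl)prop-2-enoyl]oxy}propan-2-yl]-2,3-dihydro-1-benzofuran-5-yl]prop-2-enoate | C[C@@H](COC(=O)/C=C/c1ccc(O)cc1)[C@@H]1Cc2cc(/C=C/C(=O)OC(C)(C)C)ccc2O1 | intermediate
17 | (2E)-3-[(2S)-2-[(2S)-1-{[(2E)-3-(4-hydroxyphenyl)prop-2-enoyl]oxy}propan-2-yl]-2,3-dihydro-1-benzofuran-5-yl]prop-2-enoic acid | C[C@@H](COC(=O)/C=C/c1ccc(O)cc1)[C@@H]1Cc2cc(/C=C/C(=O)O)ccc2O1 | target

## Step count and least certain steps

Total step count: 8. Longest linear sequence: 8 steps (1 → 17); 2, 4, 5, 13 and 15 enter as purchased materials.

**Step 2 (key step).** The unsubstituted methide has no substituent to help organise the transition state, so facial selection by the ammonium group may be incomplete, and the methide may oligomerise before it is captured. Fallback, from 3 and 4 and returning at 8: 4 is quaternised with 1,4-diazabicyclo[2.2.2]octane to the achiral salt 1-{2-[methoxy(methyl)amino]-2-oxoethyl}-4-aza-1-azoniabicyclo[2.2.2]octane bromide F1. The same Cs2CO3-mediated annulation with 3 then gives racemic 5-bromo-N-methoxy-N-methyl-2,3-dihydro-1-benzofuran-2-carboxamide F2. Its enantiomers are separated by preparative chromatography on a chiral polysaccharide phase, and the (S)-enantiomer is 8. This replaces asymmetric induction by resolution.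

**Step 5.** The resident C2 stereocentre may oppose the ligand (mismatched pairing) and erode facial selectivity. Fallback, from 10 and returning at 12: substrate-directed hydroboration with catecholborane and RhCl(PPh3)3 in THF, a catalysed process that on 1,1-disubstituted allylic ethers is expected to favour the syn product, the reverse of the uncatalysed reaction. It would give the catechol boronate 2-{(2S)-2-[(2S)-5-bromo-2,3-dihydro-1-benzofuran-2-yl]propyl}-1,3,2-benzodioxaborole F3, which is oxidised in the same flask with NaOH/H2O2 to 12. Stereocontrol then comes from the substrate instead of the ligand.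

**Step 4.** Partial loss of configuration at C2 through enolisation of the α-aryloxy ketone during the warm titanium step, or incomplete methylenation. Fallback, from 9 and returning at 10: Peterson olefination. Addition of Me3SiCH2MgCl pre-mixed with anhydrous CeCl3 in THF at −78 °C, a weakly basic organocerium reagent, gives 2-[(2S)-5-bromo-2,3-dihydro-1-benzofuran-2-yl]-1-(trimethylsilyl)propan-2-ol F4 (either carbinol epimer serves). Elimination with KH in THF at 0 °C then gives 10.

**Step 7.** Competing O-alkylation of the phenol, or slow displacement at the β-branched primary carbon with reduction of the azo reagent as the main event. Fallback, from 14 and returning at 16: the cinnamoyl C=C is built instead of the ester C–O bond. Heating 14 with Meldrum's acid in toluene at 100 °C gives the malonic half ester 3-{(2S)-2-[(2S)-5-[(1E)-3-tert-butoxy-3-oxoprop-1-en-1-yl]-2,3-dihydro-1-benzofuran-2-yl]propoxy}-3-oxopropanoic acid F5. Knoevenagel–Doebner condensation of F5 with 4-hydroxybenzaldehyde (pyridine, catalytic piperidine, 60 °C) then gives 16 with loss of CO2 and water.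

**Step 8.** tert-Butylation of the electron-rich phenol ring by the released cation, or acid-promoted addition to the cinnamoyl double bonds. Fallback, from 12 and returning at 17: the ester protecting group is avoided altogether. Mitsunobu esterification of 12 with 15 (PPh3, DIAD, THF) gives (2S)-2-[(2S)-5-bromo-2,3-dihydro-1-benzofuran-2-yl]propyl (2E)-3-(4-hydroxyphenyl)prop-2-enoate F6. A Heck reaction of F6 with acrylic acid (Pd(OAc)2, P(o-tol)3, Et3N, DMF, 100 °C) then gives 17 directly.

## Further compounds

F1 | step 2 | 1-{2-[methoxy(methyl)amino]-2-oxoethyl}-4-aza-1-azoniabicyclo[2.2.2]octane bromide | CON(C)C(=O)C[N+]12CCN(CC1)CC2.[Br-]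
F2 | step 2 | racemic 5-bromo-N-methoxy-N-methyl-2,3-dihydro-1-benzofuran-2-carboxamide | CON(C)C(=O)C1Cc2cc(Br)ccc2O1
F3 | step 5 | 2-{(2S)-2-[(2S)-5-bromo-2,3-dihydro-1-benzofuran-2-yl]propyl}-1,3,2-benzodioxaborole | C[C@@H](CB1Oc2ccccc2O1)[C@@H]1Cc2cc(Br)ccc2O1
F4 | step 4 | 2-[(2S)-5-bromo-2,3-dihydro-1-benzofuran-2-yl]-1-(trimethylsilyl)propan-2-ol | CC(O)(C[Si](C)(C)C)[C@@H]1Cc2cc(Br)ccc2O1
F5 | step 7 | 3-{(2S)-2-[(2S)-5-[(1E)-3-tert-butoxy-3-oxoprop-1-en-1-yl]-2,3-dihydro-1-benzofuran-2-yl]propoxy}-3-oxopropanoic acid | C[C@@H](COC(=O)CC(=O)O)[C@@H]1Cc2cc(/C=C/C(=O)OC(C)(C)C)ccc2O1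
F6 | step 8 | (2S)-2-[(2S)-5-bromo-2,3-dihydro-1-benzofuran-2-yl]propyl (2E)-3-(4-hydroxyphenyl)prop-2-enoate | C[C@@H](COC(=O)/C=C/c1ccc(O)cc1)[C@@H]1Cc2cc(Br)ccc2O1
A1 | alternative 1 | 4-bromo-2-iodophenol | Oc1ccc(Br)cc1I
A2 | alternative 1 | tert-butyl(dimethyl)[(2-methylidenebut-3-en-1-yl)oxy]silane | C=CC(=C)CO[Si](C)(C)C(C)(C)C
A3 | alternative 1 | tert-butyl({2-[(2S)-5-bromo-2,3-dihydro-1-benzofuran-2-yl]prop-2-en-1-yl}oxy)dimethylsilane | C=C(CO[Si](C)(C)C(C)(C)C)[C@@H]1Cc2cc(Br)ccc2O1
A4 | alternative 2 | methyl (2S)-3-hydroxy-2-methylpropanoate | C[C@@H](CO)C(=O)OC
A5 | alternative 2 | N'-[(E)-{5-bromo-2-[(2R)-3-{[tert-butyl(dimethyl)silyl]oxy}-2-methylpropoxy]phenyl}methylidene]-4-methylbenzenesulfonohydrazide | C[C@@H](CO[Si](C)(C)C(C)(C)C)COc1ccc(Br)cc1/C=N/NS(=O)(=O)c1ccc(C)cc1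
A6 | alternative 2 | tert-butyl({(2S)-2-[(2S)-5-bromo-2,3-dihydro-1-benzofuran-2-yl]propyl}oxy)dimethylsilane | C[C@@H](CO[Si](C)(C)C(C)(C)C)[C@@H]1Cc2cc(Br)ccc2O1
A7 | alternative 3 | 4-bromo-2-[(2E)-but-2-en-1-yl]phenol | C/C=C/Cc1cc(Br)ccc1O
A8 | alternative 3 | methyl (2R)-2-[(2S)-5-bromo-2,3-dihydro-1-benzofuran-2-yl]propanoate | C[C@@H](C(=O)OC)[C@@H]1Cc2cc(Br)ccc2O1
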